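The route rests on cutting C7–C8 as the retron of a [2,3]-Wittig rearrangement. C7(OH)–C8(Me)–C9(Me)=C10 is a homoallylic alcohol whose carbinol carbon sits on C6 of the 2-pyrone. C6 is the ε-terminus of the vinylogous ester O=C2–C3=C4–C5=C6, so a C6–CH2–O ether is acidic enough to serve as the carbanion terminus. In one operation, the last step, the shift bonds the intact pyrone to the chain, forms C7–C8, sets C7 and C8, builds the E C9=C10 alkene and only then unveils the labile skipped diene at C11. The precursor is the pyron-6-ylmethyl ether of a 10,11-syn dienol. Its C10–O stereocentre is traded for C7 and C8.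

Key step: step 11

Remark on numbering: pyrone O1, C2 (C=O), C3 (Me), C4 (OMe), C5, C6. Side chain C7 (OH), C8 (Me), C9 (Me)=C10, C11 (Me), C12=C13 (Me), C14 (OH), C15. The SMILES reads as (7S,8S,9E,11R,12E,14R), with the C7-OH and C8-Me anti in the zigzag drawing. These numbers are also used for the fragments.
Assumption: compounds 1, 5, 9 and 13 are taken as commercial.

Step 1
Reactants: 1 pent-3-yn-2-one
Product: 2 (S)-pent-3-yn-2-ol
Conditions: RuCl[(S,S)-TsDPEN](p-cymene) (cat.), i-PrOH, rt
Reagents that add atoms: none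
Why: Noyori asymmetric transfer hydrogenation, in which the alkynyl group takes the place usually held by an aryl group in the six-membered Ru–H/N–H transition state, so the (S,S)-catalyst should give the (S)-carbinol (future C11) and leave the triple bond alone.

Step 2
Reactants: 2 (S)-pent-3-yn-2-ol
Product: 3 (S)-pent-3-yn-2-yl methanesulfonate
Conditions: MsCl, Et3N, CH2Cl2, −78 to 0 °C
Reagents that add atoms: methanesulfonyl chloride, CS(=O)(=O)Cl
Why: Standard O-mesylation that does not touch the C–O bond, so the (S) configuration is kept.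

Step 3
Reactants: 3 (S)-pent-3-yn-2-yl methanesulfonate
Product: 4 (aR)-tributyl(penta-2,3-dien-2-yl)stannane
Conditions: Bu3SnH, LDA, THF, 0 °C; CuBr·SMe2, −78 °C; then 3, THF, −78 °C
Reagents that add atoms: tributyltin hydride, CCCC[SnH](CCCC)CCCC
Why: Anti-SN2′ displacement of a propargylic mesylate by a stannylcopper reagent, a well-known entry to enantioenriched allenylstannanes, in which tin enters the distal alkyne carbon (future C13) opposite to the leaving mesylate and so turns the (S) centre into the (aR) axis.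

Step 4
Reactants: 4 (aR)-tributyl(penta-2,3-dien-2-yl)stannane; 5 (E)-2-methylbut-2-enal (tiglaldehyde)
Product: 6 (2E,4R,5S)-3,5-dimethyloct-2-en-6-yn-4-ol
Conditions: BF3·OEt2, CH2Cl2, −78 °C; aq NaHCO3
Reagents that add atoms: none
Why: Lewis acid promoted SE2′ addition of a chiral allenylstannane to an aldehyde, in which the aldehyde bonds to C11 anti to tin, fixing (11S), and the open antiperiplanar transition state keeps the branched alkenyl group of 5 away from the allene methyl, giving the 10,11-syn adduct, (10R).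

Step 5
Reactants: 6 (2E,4R,5S)-3,5-dimethyloct-2-en-6-yn-4-ol
Product: 8 (2E,4R,5S,6E)-7-iodo-3,5-dimethylocta-2,6-dien-4-ol, via alkenylzirconocene alkoxide 7 (not isolated)
Conditions: Cp2Zr(H)Cl (2.5 equiv), THF, rt to 40 °C; then I2, THF, 0 °C
Reagents that add atoms: iodine, II
Why: Hydrozirconation with the Schwartz reagent and iodinolysis, in which the first equivalent is taken by the hydroxyl group, syn addition puts zirconium on the less hindered C13 next to methyl (helped by equilibration with excess reagent), the trisubstituted C8=C9 alkene is too hindered to react, and iodine replaces zirconium with retention to give the E-iodide.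

Step 6
Reactants: 9 4-hydroxy-3,6-dimethyl-2H-pyran-2-one
Product: 10 4-methoxy-3,6-dimethyl-2H-pyran-2-one
Conditions: Me2SO4, K2CO3, acetone, reflux
Reagents that add atoms: dimethyl sulfate, COS(=O)(=O)OC
Why: O-Methylation of the vinylogous acid under mild base, which for 4-hydroxy-2-pyrones goes to the C4 oxygen and keeps the 2-pyrone form.

Step 7
Reactants: 10 4-methoxy-3,6-dimethyl-2H-pyran-2-one
Product: 11 6-(bromomethyl)-4-methoxy-3-methyl-2H-pyran-2-one
Conditions: NBS, AIBN (cat.), PhCF3, reflux
Reagents that add atoms: N-bromosuccinimide, O=C1CCC(=O)N1Br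
Why: Wohl–Ziegler bromination, known for 4-methoxy-6-methyl-2-pyrones, in which hydrogen abstraction from the 6-methyl group gives the radical delocalised over C5, C3 and the lactone carbonyl, while the 3-methyl group behaves like the less reactive α-methyl of an acrylate and blocks C3 against ionic bromination.

Step 8
Reactants: 8 (2E,4R,5S,6E)-7-iodo-3,5-dimethylocta-2,6-dien-4-ol; 11 6-(bromomethyl)-4-methoxy-3-methyl-2H-pyran-2-one
Product: 12 6-({[(2E,4R,5S,6E)-7-iodo-3,5-dimethylocta-2,6-dien-4-yl]oxy}methyl)-4-methoxy-3-methyl-2H-pyran-2-one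
Conditions: AgOTf, 2,6-di-tert-butyl-4-methylpyridine, 4 Å MS, CH2Cl2, 0 °C to rt, dark
Reagents that add atoms: none
Why: Silver-assisted Williamson-type etherification under non-basic conditions, in which halide abstraction makes the primary, SN1-inert pyronylmethyl carbon electrophilic enough for the hindered C10–OH, the hindered pyridine only scavenges acid so that the acidic C7–H and the pyrone ring are spared, and the C10–O bond is never broken, so C10 and C11 are kept.

Step 9
Reactants: 12 6-({[(2E,4R,5S,6E)-7-iodo-3,5-dimethylocta-2,6-dien-4-yl]oxy}methyl)-4-methoxy-3-methyl-2H-pyran-2-one; 13 tributyl(1-ethoxyvinyl)stannane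
Product: 15 6-({[(2E,4R,5S,6E)-3,5,7-trimethyl-8-oxonona-2,6-dien-4-yl]oxy}methyl)-4-methoxy-3-methyl-2H-pyran-2-one, via ethoxydiene 14 (not isolated)
Conditions: Pd(PPh3)4 (cat.), CuI (cat.), DMF, 60 °C; then 1 M HCl, THF, 0 °C
Reagents that add atoms: tributyl(1-ethoxyvinyl)stannane 13, C=C(OCC)[Sn](CCCC)(CCCC)CCCC; water, O
Why: Stille coupling of an alkenyl iodide with an acyl anion equivalent keeps the E geometry of C12=C13, and brief mild acid hydrolysis of enol ether 14 gives the methyl enone (C14, C15) without touching the allylic ether or C11.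

Step 10
Reactants: 15 6-({[(2E,4R,5S,6E)-3,5,7-trimethyl-8-oxonona-2,6-dien-4-yl]oxy}methyl)-4-methoxy-3-methyl-2H-pyran-2-one
Product: 16 6-({[(2E,4R,5S,6E,8R)-8-hydroxy-3,5,7-trimethylnona-2,6-dien-4-yl]oxy}methyl)-4-methoxy-3-methyl-2H-pyran-2-one
Conditions: (S)-2-methyl-CBS-oxazaborolidine (cat.), BH3·SMe2, THF, −30 °C; then MeOH
Reagents that add atoms: none
Why: Corey–Bakshi–Shibata reduction, in which the α-methylalkenyl group acts as the large and methyl as the small substituent, so the (S)-catalyst should deliver hydride to the face that gives (14R), while pyrone, ether and trisubstituted alkenes do not compete at low temperature.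

Step 11
Reactants: 16 6-({[(2E,4R,5S,6E,8R)-8-hydroxy-3,5,7-trimethylnona-2,6-dien-4-yl]oxy}methyl)-4-methoxy-3-methyl-2H-pyran-2-one
Product: 18 6-[(1S,2S,3E,5R,6E,8R)-1,8-dihydroxy-2,3,5,7-tetramethylnona-3,6-dien-1-yl]-4-methoxy-3-methyl-2H-pyran-2-one (target), via dilithium trienolate 17 (not isolated)
Conditions: LiHMDS (2.3 equiv), THF, −78 to −10 °C; aq NH4Cl
Reagents that add atoms: none
Why: Proposed new method: LiHMDS removes the C14–OH proton and then a C7–H of the C6–CH2–O group, giving trienolate 17 in which the charge runs from C7 through C6=C5 and C4=C3 to the C2 carbonyl, and C7 then bonds to C8 while the C10–O bond breaks in a concerted, suprafacial six-electron [2,3]-sigmatropic shift through the five-membered envelope C7–O–C10–C9=C8. The closest known reaction types are the [2,3]-Wittig rearrangements of benzylic allyl ethers, of α-allyloxy ester enolates and of allyloxy-1,3-dicarbonyl compounds, which indicate that even strongly stabilised oxy-carbanions rearrange; a 2-pyron-6-ylmethyl ether has not been used, and no ring is closed. C8 is controlled by 1,3-chirality transfer from C10: with the C11 residue outside (pseudo-equatorial), the (10R)-ether delivers C7 to the face of C8 on which the C10–O bond stood, which gives (8S) and, from the same conformer, the E C9=C10 alkene. C7 is controlled by the exo placement of the flat pyrone, turned away from the C9 methyl and the C8 methyl, which for the E C8=C9 alkene translates into the 7,8-anti pair, (7S). The step needs E over Z selectivity, and the stabilised anion should secure it through a late transition state in which C8 is already pyramidal, so that an inside C11 residue would clash with C7 and the C8 methyl (the opposite of the early, Z-selective Wittig–Still case). It also needs site selectivity, which the substrate provides because C3 is blocked by methyl, bonding from C5 would be a forbidden eight-electron shift, the C12=C13 alkene is out of reach of C7, and C11–H becomes bis-allylic only in the product alkoxide and is beyond the reach of LiHMDS, so C11 and C14 stay untouched.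

Compound list
1 | pent-3-yn-2-one | CC#CC(C)=O | starting material
2 | (S)-pent-3-yn-2-ol | C[C@H](O)C#CC | intermediate
3 | (S)-pent-3-yn-2-yl methanesulfonate | C[C@H](OS(C)(=O)=O)C#CC | intermediate
4 | (aR)-tributyl(penta-2,3-dien-2-yl)stannane | CC([H])=[C@]=C(C)[Sn](CCCC)(CCCC)CCCC | intermediate
5 | (E)-2-methylbut-2-enal (tiglaldehyde) | C/C=C(\C)C=O | starting material
6 | (2E,4R,5S)-3,5-dimethyloct-2-en-6-yn-4-ol | C/C=C(\C)[C@H](O)[C@@H](C)C#CC | intermediate
7 | (E)-C13-alkenylzirconocene chloride carrying a C10–O–ZrCp2Cl alkoxide (Cp drawn η1) | C/C=C(\C)[C@H](O[Zr](Cl)(C1C=CC=C1)C1C=CC=C1)[C@@H](C)/C=C(\C)[Zr](Cl)(C1C=CC=C1)C1C=CC=C1 | intermediate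
8 | (2E,4R,5S,6E)-7-iodo-3,5-dimethylocta-2,6-dien-4-ol | C/C=C(\C)[C@H](O)[C@@H](C)/C=C(\C)I | intermediate
9 | 4-hydroxy-3,6-dimethyl-2H-pyran-2-one | Cc1cc(O)c(C)c(=O)o1 | starting material
10 | 4-methoxy-3,6-dimethyl-2H-pyran-2-one | COc1cc(C)oc(=O)c1C | intermediate
11 | 6-(bromomethyl)-4-methoxy-3-methyl-2H-pyran-2-one | COc1cc(CBr)oc(=O)c1C | intermediate
12 | 6-({[(2E,4R,5S,6E)-7-iodo-3,5-dimethylocta-2,6-dien-4-yl]oxy}methyl)-4-methoxy-3-methyl-2H-pyran-2-one | COc1cc(CO[C@@H](/C(C)=C/C)[C@@H](C)/C=C(\C)I)oc(=O)c1C | intermediate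
13 | tributyl(1-ethoxyvinyl)stannane | C=C(OCC)[Sn](CCCC)(CCCC)CCCC | starting material
14 | 6-({[(2E,4R,5S,6E)-8-ethoxy-3,5,7-trimethylnona-2,6,8-trien-4-yl]oxy}methyl)-4-methoxy-3-methyl-2H-pyran-2-one | COc1cc(CO[C@@H](/C(C)=C/C)[C@@H](C)/C=C(\C)C(=C)OCC)oc(=O)c1C | intermediate
15 | 6-({[(2E,4R,5S,6E)-3,5,7-trimethyl-8-oxonona-2,6-dien-4-yl]oxy}methyl)-4-methoxy-3-methyl-2H-pyran-2-one | COc1cc(CO[C@@H](/C(C)=C/C)[C@@H](C)/C=C(\C)C(C)=O)oc(=O)c1C | intermediate
16 | 6-({[(2E,4R,5S,6E,8R)-8-hydroxy-3,5,7-trimethylnona-2,6-dien-4-yl]oxy}methyl)-4-methoxy-3-methyl-2H-pyran-2-one | COc1cc(CO[C@@H](/C(C)=C/C)[C@@H](C)/C=C(\C)[C@@H](C)O)oc(=O)c1C | intermediate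
17 | dilithium salt of 16: C14 alkoxide and C7–C2 trienolate (6-alkylidene-6H-pyran-2-olate) | [Li+].[Li+].COC1=CC(=CO[C@@H](/C(C)=C/C)[C@@H](C)/C=C(\C)[C@@H](C)[O-])OC([O-])=C1C | intermediate
18 | 6-[(1S,2S,3E,5R,6E,8R)-1,8-dihydroxy-2,3,5,7-tetramethylnona-3,6-dien-1-yl]-4-methoxy-3-methyl-2H-pyran-2-one | COc1cc([C@@H](O)[C@@H](C)/C(C)=C/[C@@H](C)/C=C(\C)[C@@H](C)O)oc(=O)c1C | target

Total step count: 11. Longest linear sequence: 9 (steps 1–5 and 8–11).

Steps most likely to fail

1. Step 11 (Proposed new method). Three things may go wrong.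
 - E/Z control may be lost if the C11 residue moves to the inside position to relieve its strain against the C9 methyl.
 - The 7,8-anti selectivity may erode if the pyrone adopts the endo orientation.
 - The over-stabilised anion may rearrange slowly, with a [1,2]-shift setting in on warming.

 The fallback uses known chemistry, sets out from 8 and comes back at 18. It keeps the C10-to-C8 chirality transfer but moves it into a chair [3,3] process and builds the pyrone classically. Johnson orthoester Claisen rearrangement of 8 (MeC(OEt)3, cat. EtCO2H, xylene, 135 °C) should give ethyl (3R,4E,6R,7E)-8-iodo-3,4,6-trimethylnona-4,7-dienoate F1. The dianion of ethyl 2-methylacetoacetate (NaH, then n-BuLi) is acylated by F1 to the 3,5-dioxo ester F2. DBU in hot toluene closes F2 to the 4-hydroxy-2-pyrone F3, and Me2SO4/K2CO3 gives the 4-methoxy-2-pyrone F4. Stille coupling with 13 passes through the ethoxydiene F5, and mild hydrolysis gives the enone F6. CBS reduction as in step 10 gives the 7-deoxy alcohol F7. Finally, double deprotonation with LiHMDS is followed by Davis hydroxylation of the C7 trienolate. The matched enantiomer of (camphorsulfonyl)oxaziridine is used, so that reagent control is supported by the C8 centre, and this installs the (7S)-hydroxyl and gives 18.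

2. Step 8. The hindered C10–OH may be alkylated too slowly, so that decomposition of the activated pyronylmethyl electrophile or acid-induced ionisation of the allylic alcohol takes over.

 The fallback sets out from 8 and comes back at 12. The ether oxygen is first attached to a robust two-carbon unit, and the pyrone is then grown on it. O-Alkylation of 8 with 2-bromo-N-methoxy-N-methylacetamide (NaH, THF) gives the Weinreb amide F8. Addition of the dianion of ethyl 2-methylacetoacetate gives the 3,5-dioxo ester F9, and DBU closes it to the 4-hydroxy-2-pyrone F10. Me2SO4/K2CO3 then gives 12. This path also makes steps 6 and 7 unnecessary.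

3. Step 7. Site selectivity between the 6-methyl and 3-methyl groups may be poor, and the first product may be brominated a second time.

 The fallback sets out from 10 and comes back at 11. The radical step is replaced by polar chemistry that can only use the vinylogous position. Deprotonation of 10 (LiHMDS, THF, −78 °C) and hydroxylation with 2-(phenylsulfonyl)-3-phenyloxaziridine gives 6-(hydroxymethyl)-4-methoxy-3-methyl-2H-pyran-2-one F11. An Appel reaction (CBr4, PPh3, CH2Cl2) converts it into 11.

Further compounds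
F1 | step 11 | ethyl (3R,4E,6R,7E)-8-iodo-3,4,6-trimethylnona-4,7-dienoate | CCOC(=O)C[C@@H](C)/C(C)=C/[C@@H](C)/C=C(\C)I
F2 | step 11 | ethyl (7R,8E,10R,11E)-12-iodo-2,7,8,10-tetramethyl-3,5-dioxotrideca-8,11-dienoate (C2 epimers) | CCOC(=O)C(C)C(=O)CC(=O)C[C@@H](C)/C(C)=C/[C@@H](C)/C=C(\C)I
F3 | step 11 | 4-hydroxy-6-[(2R,3E,5R,6E)-7-iodo-2,3,5-trimethylocta-3,6-dien-1-yl]-3-methyl-2H-pyran-2-one | Cc1c(O)cc(C[C@@H](C)/C(C)=C/[C@@H](C)/C=C(\C)I)oc1=O
F4 | step 11 | 6-[(2R,3E,5R,6E)-7-iodo-2,3,5-trimethylocta-3,6-dien-1-yl]-4-methoxy-3-methyl-2H-pyran-2-one | COc1cc(C[C@@H](C)/C(C)=C/[C@@H](C)/C=C(\C)I)oc(=O)c1C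
F5 | step 11 | 6-[(2R,3E,5R,6E)-8-ethoxy-2,3,5,7-tetramethylnona-3,6,8-trien-1-yl]-4-methoxy-3-methyl-2H-pyran-2-one | COc1cc(C[C@@H](C)/C(C)=C/[C@@H](C)/C=C(\C)C(=C)OCC)oc(=O)c1C
F6 | step 11 | 4-methoxy-3-methyl-6-[(2R,3E,5R,6E)-2,3,5,7-tetramethyl-8-oxonona-3,6-dien-1-yl]-2H-pyran-2-one | COc1cc(C[C@@H](C)/C(C)=C/[C@@H](C)/C=C(\C)C(C)=O)oc(=O)c1C
F7 | step 11 | 6-[(2R,3E,5R,6E,8R)-8-hydroxy-2,3,5,7-tetramethylnona-3,6-dien-1-yl]-4-methoxy-3-methyl-2H-pyran-2-one | COc1cc(C[C@@H](C)/C(C)=C/[C@@H](C)/C=C(\C)[C@@H](C)O)oc(=O)c1C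
F8 | step 8 | 2-{[(2E,4R,5S,6E)-7-iodo-3,5-dimethylocta-2,6-dien-4-yl]oxy}-N-methoxy-N-methylacetamide | CON(C)C(=O)CO[C@@H](/C(C)=C/C)[C@@H](C)/C=C(\C)I
F9 | step 8 | ethyl 6-{[(2E,4R,5S,6E)-7-iodo-3,5-dimethylocta-2,6-dien-4-yl]oxy}-2-methyl-3,5-dioxohexanoate (C2 epimers) | CCOC(=O)C(C)C(=O)CC(=O)CO[C@@H](/C(C)=C/C)[C@@H](C)/C=C(\C)I
F10 | step 8 | 4-hydroxy-6-({[(2E,4R,5S,6E)-7-iodo-3,5-dimethylocta-2,6-dien-4-yl]oxy}methyl)-3-methyl-2H-pyran-2-one | Cc1c(O)cc(CO[C@@H](/C(C)=C/C)[C@@H](C)/C=C(\C)I)oc1=O
F11 | step 7 | 6-(hydroxymethyl)-4-methoxy-3-methyl-2H-pyran-2-one | COc1cc(CO)oc(=O)c1C
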